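## Retrosynthetic overview

1. Last bond: the C3–O ester, giving the trans-(2R,3S)-diol core and (2Z)-2-(acetoxymethyl)but-2-enoic acid.
2. Key bond: C2–C3 (then O1–C2), from 5-acetyl-2,4-dihydroxybenzaldehyde and a chiral sulfonium 2-methylallylide. The ylide carbon is a carbanion that afterwards loses its sulfide, so it is a reversed-polarity (d1) stand-in for an α-aryloxy-allyl anion. It joins the aldehyde carbon to the future O-bearing C2, two carbons that are both electrophilic by nature, and both stereocentres arise here.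
3. Rings: the benzene ring is bought; a transient oxirane and then the dihydrofuran ring form in the key step.
4. Supporting bonds: aryl–acetyl from the aryl bromide and an acetyl-anion equivalent (1-ethoxyvinylstannane); the Z-acid from tert-butyl but-2-ynoate by syn-hydroalumination and formaldehyde trapping.

Assumption: the ylide from the (1S,4S,5S)-sulfide is taken to react through the face remote from its CMe2 bridge carbon and so give the (2S,3S)-epoxide; if the first run shows the opposite sense, the (1R,4R,5R)-sulfide is used and nothing else changes.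

## Route

Step 1
Reactants: 1 5-bromo-2,4-dihydroxybenzaldehyde
Product: 3 5-acetyl-2,4-dihydroxybenzaldehyde, via enol ether 2 (not isolated)
Conditions: tributyl(1-ethoxyvinyl)stannane (1.3 equiv), Pd(PPh3)4 (5 mol %), 1,4-dioxane, 100 °C; then 1 M HCl, THF, rt
Reagents that add atoms: tributyl(1-ethoxyvinyl)stannane CCCC[Sn](CCCC)(CCCC)C(=C)OCC; water O
Why: Stille coupling of the aryl bromide with an acetyl-anion equivalent tolerates the free phenols and the aldehyde, and dilute acid hydrolyses aryl enol ether 2 to the methyl ketone; no stereocentre is formed.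

Step 2
Reactants: 4 (1S,4S,5S)-4,7,7-trimethyl-6-thiabicyclo[3.2.1]octane (isothiocineole, commercial)
Product: 5 (1S,4S,5S,6S)-4,7,7-trimethyl-6-(2-methylprop-2-en-1-yl)-6-thiabicyclo[3.2.1]octan-6-ium trifluoromethanesulfonate
Conditions: 3-bromo-2-methylprop-1-ene (1.5 equiv), LiOSO2CF3 (2 equiv), CH2Cl2/H2O 1:1, rt, 24 h
Reagents that add atoms: 3-bromo-2-methylprop-1-ene C=C(C)CBr; lithium trifluoromethanesulfonate [Li+].[O-]S(=O)(=O)C(F)(F)F
Why: SN2 S-alkylation by the allylic bromide, driven by bromide-to-triflate exchange, takes place on the exo lone pair of sulfur and gives one sulfonium diastereomer (new sulfur stereocentre, 6S).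

Step 3
Reactants: 3 5-acetyl-2,4-dihydroxybenzaldehyde; 5 (1S,4S,5S,6S)-4,7,7-trimethyl-6-(2-methylprop-2-en-1-yl)-6-thiabicyclo[3.2.1]octan-6-ium trifluoromethanesulfonate
Product: 8 1-[(2R,3S)-3,6-dihydroxy-2-(prop-1-en-2-yl)-2,3-dihydro-1-benzofuran-5-yl]ethan-1-one, via sulfonium ylide 6 (not isolated), via trans-epoxide 7 (not isolated)
Conditions: 3, KOtBu (2.0 equiv), THF/DMF 4:1, −40 °C; then 5 (1.2 equiv), KOtBu (1.2 equiv), −40 °C → rt; then 40 °C, 2 h; aq NH4Cl
Reagents that add atoms: none
Why: Proposed new method: ylide 6 adds through its open face to the aldehyde carbon of the bis-phenoxide of 3, and anti-betaine collapse gives the trans-(2S,3S)-vinyl epoxide 7, which fixes C3 as S under reagent control. The ortho phenoxide then opens 7 at its allylic carbon with inversion (5-endo SN2), so C2 becomes R and the ring is 2,3-trans. The closest known reactions are the isothiocineole-mediated asymmetric Corey–Chaykovsky epoxidation with allylic sulfonium salts and the salicylaldehyde plus sulfur ylide synthesis of 2,3-dihydrobenzofuran-3-ols.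

Step 4
Reactants: 9 tert-butyl but-2-ynoate
Product: 12 tert-butyl (2Z)-2-[(acetyloxy)methyl]but-2-enoate, via vinylalane 10 (not isolated), via aluminium alkoxide 11 (not isolated)
Conditions: iBu2AlH (1.1 equiv), NMO (1.1 equiv), THF, 0 °C; CH2O (gas, from cracked paraformaldehyde), 0 °C → rt; then Ac2O, pyridine, DMAP (5 mol %), 0 °C
Reagents that add atoms: formaldehyde C=O; acetic anhydride CC(=O)OC(C)=O
Why: Amine-oxide-moderated syn-hydroalumination puts aluminium on the α-carbon and hydride cis to it on the β-carbon, so the β-methyl ends cis to the ester (Z). The α-alumino acrylate adds to formaldehyde with this geometry kept (vinylalumination, an aldol-type addition), and the aluminium alkoxide is acetylated in the same flask as in reductive acetylation of esters.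

Step 5
Reactants: 12 tert-butyl (2Z)-2-[(acetyloxy)methyl]but-2-enoate
Product: 13 (2Z)-2-[(acetyloxy)methyl]but-2-enoic acid
Conditions: CF3CO2H/CH2Cl2 1:4, 0 °C → rt
Reagents that add atoms: none
Why: Acidolysis of the tert-butyl ester (loss of the tert-butyl cation as isobutene) leaves the primary acetate and the Z-trisubstituted alkene untouched at room temperature.

Step 6
Reactants: 8 1-[(2R,3S)-3,6-dihydroxy-2-(prop-1-en-2-yl)-2,3-dihydro-1-benzofuran-5-yl]ethan-1-one; 13 (2Z)-2-[(acetyloxy)methyl]but-2-enoic acid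
Product: 15 (2R,3S)-5-acetyl-6-hydroxy-2-(prop-1-en-2-yl)-2,3-dihydro-1-benzofuran-3-yl (2Z)-2-[(acetyloxy)methyl]but-2-enoate (CNP0193314.3), via acid chloride 14 (not isolated)
Conditions: 13, 1-chloro-N,N,2-trimethylprop-1-en-1-amine (1.05 equiv), CH2Cl2, 0 °C; then 8, pyridine (2 equiv), −20 → 0 °C
Reagents that add atoms: none
Why: The α-chloroenamine makes acid chloride 14 under neutral conditions, and pyridine-mediated acylation (nucleophilic acyl substitution) then takes the secondary benzylic alcohol in preference to the phenol, whose OH is hydrogen-bonded to the ortho acetyl group. The C3–O bond is not broken, so both stereocentres and the Z-alkene are kept.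

## Compound list

1 | 5-bromo-2,4-dihydroxybenzaldehyde | O=Cc1cc(Br)c(O)cc1O | starting material
2 | 5-(1-ethoxyethenyl)-2,4-dihydroxybenzaldehyde | C=C(OCC)c1cc(C=O)c(O)cc1O | intermediate
3 | 5-acetyl-2,4-dihydroxybenzaldehyde | CC(=O)c1cc(C=O)c(O)cc1O | intermediate
4 | (1S,4S,5S)-4,7,7-trimethyl-6-thiabicyclo[3.2.1]octane (isothiocineole) | C[C@H]1CC[C@H]2C[C@@H]1SC2(C)C | starting material
5 | (1S,4S,5S,6S)-4,7,7-trimethyl-6-(2-methylprop-2-en-1-yl)-6-thiabicyclo[3.2.1]octan-6-ium trifluoromethanesulfonate | C[C@H]1CC[C@H]2C[C@@H]1[S@+](CC(C)=C)C2(C)C.[O-]S(=O)(=O)C(F)(F)F | intermediate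
6 | (1S,4S,5S,6S)-4,7,7-trimethyl-6-thiabicyclo[3.2.1]octan-6-ium-6-yl 2-methylprop-2-en-1-ide (sulfonium 2-methylallylide) | C[C@H]1CC[C@H]2C[C@@H]1[S@+]([CH-]C(C)=C)C2(C)C | intermediate
7 | 1-{2,4-dihydroxy-5-[(2S,3S)-3-(prop-1-en-2-yl)oxiran-2-yl]phenyl}ethan-1-one (present as its phenoxide) | CC(=O)c1cc([C@@H]2O[C@H]2C(C)=C)c(O)cc1O | intermediate
8 | 1-[(2R,3S)-3,6-dihydroxy-2-(prop-1-en-2-yl)-2,3-dihydro-1-benzofuran-5-yl]ethan-1-one | C=C(C)[C@H]1Oc2cc(O)c(C(C)=O)cc2[C@@H]1O | intermediate
9 | tert-butyl but-2-ynoate | CC#CC(=O)OC(C)(C)C | starting material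
10 | tert-butyl (2E)-2-[bis(2-methylpropyl)alumanyl]but-2-enoate | C/C=C(\C(=O)OC(C)(C)C)[Al](CC(C)C)CC(C)C | intermediate
11 | tert-butyl (2Z)-2-({[bis(2-methylpropyl)alumanyl]oxy}methyl)but-2-enoate | C/C=C(\C(=O)OC(C)(C)C)CO[Al](CC(C)C)CC(C)C | intermediate
12 | tert-butyl (2Z)-2-[(acetyloxy)methyl]but-2-enoate | C/C=C(\C(=O)OC(C)(C)C)COC(C)=O | intermediate
13 | (2Z)-2-[(acetyloxy)methyl]but-2-enoic acid | C/C=C(\C(=O)O)COC(C)=O | intermediate
14 | (2Z)-2-[(acetyloxy)methyl]but-2-enoyl chloride | C/C=C(\C(Cl)=O)COC(C)=O | intermediate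
15 | (2R,3S)-5-acetyl-6-hydroxy-2-(prop-1-en-2-yl)-2,3-dihydro-1-benzofuran-3-yl (2Z)-2-[(acetyloxy)methyl]but-2-enoate | C=C(C)[C@H]1Oc2cc(O)c(C(C)=O)cc2[C@@H]1OC(=O)/C(=C\C)COC(C)=O | target

## Step count and risks

Total step count: 6. Longest linear sequence: 3 steps (1 → 3 → 8 → 15; equally 9 → 12 → 13 → 15).

Most likely to fail, step 3. The bulky chiral ylide must add to a doubly deprotonated, deactivated aldehyde; the epoxide must then close to the furan ring, not stall or ionise at the benzylic carbon; and the ee depends on the assumed facial sense. The fallback sets out from 3 and comes back at 8. Aldehyde 3 is annulated with the small, more reactive achiral ylide thiolanium 2-methylallylide F2, made in the flask with KOtBu in DMSO from 1-(2-methylprop-2-en-1-yl)thiolan-1-ium bromide F1 (itself from thiolane and 3-bromo-2-methylprop-1-ene). The racemic trans-epoxide, 7 plus its (2R,3R)-enantiomer F3, cyclises as before to racemic trans-diol, 8 plus the (2S,3R)-diol F4. Candida antarctica lipase B and vinyl acetate in MTBE then acylate the (3S)-alcohol selectively, the sense expected by analogy with 1-indanol-type benzylic alcohols, to give the (2R,3S)-3-acetate F5 and leave F4. F5 is separated and its acetate removed with K2CO3 in MeOH at 0 °C, which returns to 8.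

Second, step 6. The phenol may compete for the acid chloride, the angelate-type Z-alkene may isomerise, and the benzylic ester may eliminate to the benzofuran. The fallback sets out from 8 and comes back at 15. Diol 8 is acylated on both hydroxyl groups with an excess of 14 (2.5 equiv, pyridine, rt) to the 3,6-bis-ester F6. The aryl ester, activated by the ortho acetyl group, is then cleaved selectively with NaHCO3 in MeOH/THF at 0 °C, which returns to 15.

Third, step 4. Trapping the vinylalane with formaldehyde, the in-flask acetylation and the Z-selectivity are all demanding in one operation. The fallback sets out from 9 and comes back at 12. Ynoate 9 is hydrostannylated with syn selectivity (Bu3SnH, Pd(PPh3)4, THF, 0 °C) to tert-butyl (2E)-2-(tributylstannyl)but-2-enoate F7. Iodine in CH2Cl2 converts this with retention into tert-butyl (2E)-2-iodobut-2-enoate F8. Stille coupling with (tributylstannyl)methanol (Pd(PPh3)4, dioxane, 90 °C) gives tert-butyl (2Z)-2-(hydroxymethyl)but-2-enoate F9, and acetylation (Ac2O, pyridine) returns to 12.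

## Further compounds

F1 | step 3 | 1-(2-methylprop-2-en-1-yl)thiolan-1-ium bromide | C=C(C)C[S+]1CCCC1.[Br-]
F2 | step 3 | thiolan-1-ium-1-yl 2-methylprop-2-en-1-ide (thiolanium 2-methylallylide) | C=C(C)[CH-][S+]1CCCC1
F3 | step 3 | 1-{2,4-dihydroxy-5-[(2R,3R)-3-(prop-1-en-2-yl)oxiran-2-yl]phenyl}ethan-1-one | CC(=O)c1cc([C@H]2O[C@@H]2C(C)=C)c(O)cc1O
F4 | step 3 | 1-[(2S,3R)-3,6-dihydroxy-2-(prop-1-en-2-yl)-2,3-dihydro-1-benzofuran-5-yl]ethan-1-one | C=C(C)[C@@H]1Oc2cc(O)c(C(C)=O)cc2[C@H]1O
F5 | step 3 | (2R,3S)-5-acetyl-6-hydroxy-2-(prop-1-en-2-yl)-2,3-dihydro-1-benzofuran-3-yl acetate | C=C(C)[C@H]1Oc2cc(O)c(C(C)=O)cc2[C@@H]1OC(C)=O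
F6 | step 6 | (2R,3S)-5-acetyl-2-(prop-1-en-2-yl)-2,3-dihydro-1-benzofuran-3,6-diyl bis{(2Z)-2-[(acetyloxy)methyl]but-2-enoate} | C=C(C)[C@H]1Oc2cc(OC(=O)/C(=C\C)COC(C)=O)c(C(C)=O)cc2[C@@H]1OC(=O)/C(=C\C)COC(C)=O
F7 | step 4 | tert-butyl (2E)-2-(tributylstannyl)but-2-enoate | C/C=C(\C(=O)OC(C)(C)C)[Sn](CCCC)(CCCC)CCCC
F8 | step 4 | tert-butyl (2E)-2-iodobut-2-enoate | C/C=C(\C(=O)OC(C)(C)C)I
F9 | step 4 | tert-butyl (2Z)-2-(hydroxymethyl)but-2-enoate | C/C=C(\C(=O)OC(C)(C)C)CO
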